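# Proposed total synthesis of the bis(bibenzyl) macrocycle CNP0329842.0 by silicon-directed Friedel–Crafts ring closure

## The problem

The target is a 20-membered ring of four benzene rings. Two diaryl ether oxygens (ring A–O–ring B and ring C–O–ring D) and two CH2CH2 bridges (ring B to ring C, ring D to ring A) hold it together. Ring A is 1,2,4-substituted: its OH is ortho to the ether oxygen and its bridge carbon is para to that oxygen. Ring B is meta-substituted and ring C is para-substituted. Ring D carries its OH para to the bridge carbon and its ether oxygen ortho to the OH. There is no stereocentre, so the task is regiochemical and entropic: each of the four links must be placed correctly on its ring, and one of them must close a large ring against chain growth. The two free phenols sit on catechol-type rings that are the most electron-rich and oxidation-prone parts of the molecule, so they must stay masked until the end. On the way, three groups need care: an aryl–silicon bond (sensitive to strong protic acid), aryl sulfonates (sensitive to hot hydroxide) and an arylacetic ester with acidic α-hydrogens. The feature that opens a simple ring closure is on ring C. Its bridge carbon is para to the ether oxygen, the position where a phenoxy ring is attacked by electrophiles. The adjacent bridge carbon can be raised to a ketone, which turns the ring B to ring C link into an arylacetyl group on ring B.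

## Retrosynthesis

**Target 20 back to ketone 17.** The two phenols of 20 are masked as methanesulfonates in 19, and the CH2 next to ring C in 19 is taken back to the carbonyl of ketone 17. The forward reactions are an ionic hydrogenation of an aryl ketone (through alcohol 18) and a hydroxide cleavage of aryl sulfonates. Neither touches a diaryl ether. The mesylates are chosen over ethers because they withdraw electrons, which the ring closure needs, and because they survive Lewis and Brønsted acid.

**Ketone 17 back to acid chloride 15.** The bond between ring C and the carbonyl carbon is cut. Three neighbouring cuts were weighed against it: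
- An ether C–O bond, closed by Ullmann or SNAr chemistry, would put the ring closure at a hindered ortho-oxygenated carbon.
- The ring D to ring A bridge, closed by a Wittig reaction, is workable but would leave the ring B to ring C bridge to be built earlier with no electronic help.
- The reverse polarity, an acyl group on ring C attacking ring B, fails because the bridge carbon of ring B is meta to its oxygen.

The chosen cut uses the innate polarity of ring C. A trimethylsilyl group on that carbon in 15 adds an ipso director, and the mesylates on rings A and D make those rings poor competitors. The precursor 15 is an open chain whose three other links are already in place. The forward reaction must close a 20-membered ring at high dilution through acylium salt 16.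

**Acid chloride 15 back to diphenol ester 12.** These are functional-group changes only: acid chloride 15 from acid 14, acid 14 from methyl ester 13, and the two mesylates of 13 from diphenol 12. The forward demands are an ester hydrolysis that spares aryl mesylates and an acid chloride formation that spares the aryl–silicon bond.

**Diphenol ester 12 back to phosphonium salt 6 and aldehyde 9.** The central C–C bond of the ring D to ring A bridge is cut through stilbene 11. A Wittig reaction is preferred to a benzylic alkylation or a cross-coupling because both halves are then simple benzaldehyde derivatives. The hydrogenation that saturates 11 also removes both benzyl ethers, so alkene reduction and phenol release cost one step. The precursors are two diaryl ethers of about equal size.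

**Phosphonium salt 6 back to aldehyde 1 and phenol 2.** Salt 6 comes from benzylic alcohol 4 (through bromide 5), and 4 from aldehyde 3. The ring A–O–ring B ether of 3 is cut at the ring A carbon. Fluoride 1 has its leaving group para to the formyl group, so phenol 2 can displace it by SNAr without a metal. The formyl group thus serves twice, as activator and as the future bridge carbon.

**Aldehyde 9 back to phenol 7 and boronic acid 8.** The ring C–O–ring D ether is cut at the ring C carbon. Ring C has no activating group for SNAr and must carry silicon, so a copper-mediated oxidative coupling at room temperature is asked for. It leaves the aldehyde, the benzyl ether and the aryl–silicon bond alone.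

## Roads not taken

**Alternative 1:** The cut is the C–O bond between the ether oxygen and ring D. The open precursor A1 carries ring D as a 2,6-dibromophenol and ring C as a 2,6-dichlorophenol, with ring A as its methyl ether. Tl(NO3)3 in methanol would oxidise the more easily oxidised dibromophenol. The ring C phenol oxygen would add to a bromine-bearing ortho carbon, and zinc would then expel bromide to give the trihalogenated macrocycle A2.
- Merits: the hindered catechol-type ether is made in the ring-closing step with the ring D hydroxyl already free beside it. Neither half needs a metal-mediated ether coupling for this link.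
- Weak points: four halogens must be installed that the target does not contain. Three must later be removed by hydrogenolysis, and ring A must be demethylated. The oxidant is a stoichiometric, toxic trivalent thallium salt. The method is established for 14- to 17-membered peptide-like rings, which are better pre-organised than a flexible 20-membered hydrocarbon chain.
- Comparison: in forming the most hindered ether last, Alternative 1 is the better idea. The chosen plan sets against it an ether made at room temperature on monomers, a ring closure that needs only one foreign atom (silicon), and a two-step end game in place of three or more.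

**Alternative 2:** Both CH2CH2 bridges are cut at their central bonds. The 22-membered dithia macrocycle A3 would be assembled by twofold thiolate alkylation between an A–O–B half and a C–O–D half. It would be oxidised to bis(sulfone) A4, and flash vacuum pyrolysis would expel two SO2 to give the target dimethyl ether A5.
- Merits: the plan is highly convergent. Thioether macrocyclisation is among the most dependable ring closures, and no arene selectivity question arises anywhere.
- Weak points: A4 is a heavy, involatile solid, so subliming it through a hot tube competes with decomposition. Each extrusion passes through a benzylic radical pair that can disproportionate instead of recombining. The scale is set by the pyrolysis apparatus, and two methyl ethers still have to be cleaved.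
- Comparison: Alternative 2 is superior in convergency and in freedom from regiochemical risk, and its step count is similar. The chosen plan sets against it a ring closure in ordinary glassware at or below room temperature and no gas-phase step.

**Alternative 3:** The cut is the C–O bond between the ether oxygen and ring B. In precursor A6, ring A carries a free phenol and ring B is a 2-trimethylsilyl-1,3-bis(triflate) with the bridge at C5. CsF would generate the 3-(triflyloxy)aryne A7. The ring A phenoxide would add at the aryne carbon remote from the remaining triflate, and protonation would give macrocyclic triflate A8.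
- Merits: the aryne precursor is symmetric, so only one aryne can form, and the remaining triflate steers the nucleophile to the correct meta relationship. The conditions are mild and free of transition metals.
- Weak points: A7 is a fleeting intermediate that cannot wait for a 20-membered ring to fold. Under dilution, capture by fluoride, solvent or a second molecule competes. The ring B building block needs several steps of its own. The surplus triflate must be removed by palladium-catalysed reduction to reach A5 before demethylation, so the end game is three steps.
- Comparison: Alternative 3 matches the chosen plan in having a built-in regiochemical guide, and it has no competing arenes. The chosen plan sets against it a reactive species that AlCl3 regenerates reversibly from the acid chloride, so ring closure can be awaited, and a shorter end game.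

Key step: step 10

## Route

Remark on the chemistry: stilbene 11 is assumed to form as a mixture of E and Z isomers. This is immaterial because step 6 saturates the double bond. Alcohol 18 is racemic and its stereocentre is removed in the same flask.

Step 1
Reactants: 1 3-(benzyloxy)-4-fluorobenzaldehyde; 2 methyl 2-(3-hydroxyphenyl)acetate
Product: 3 methyl 2-{3-[2-(benzyloxy)-4-formylphenoxy]phenyl}acetate
Conditions: K2CO3, DMF, 100 °C
Reagents that add atoms: none
Why: Nucleophilic aromatic substitution (SNAr): the phenoxide of 2 displaces fluoride para to the formyl group, which stabilises the Meisenheimer intermediate; carbonate is too weak a base to engage the arylacetate α-position to a useful extent.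

Step 2
Reactants: 3 methyl 2-{3-[2-(benzyloxy)-4-formylphenoxy]phenyl}acetate
Product: 4 methyl 2-{3-[2-(benzyloxy)-4-(hydroxymethyl)phenoxy]phenyl}acetate
Conditions: NaBH4, MeOH/THF, 0 °C
Reagents that add atoms: none
Why: Chemoselective borohydride reduction of an aryl aldehyde; the methyl ester is not reduced under these conditions.

Step 3
Reactants: 4 methyl 2-{3-[2-(benzyloxy)-4-(hydroxymethyl)phenoxy]phenyl}acetate
Product: 6 {3-(benzyloxy)-4-[3-(2-methoxy-2-oxoethyl)phenoxy]benzyl}triphenylphosphonium bromide, via benzyl bromide 5 (not isolated)
Conditions: PPh3·HBr, MeCN, reflux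
Reagents that add atoms: triphenylphosphine hydrobromide, [Br-].c1ccc([PH+](c2ccccc2)c2ccccc2)cc1
Why: One-flask conversion of an electron-rich benzylic alcohol into its phosphonium salt: HBr turns the alcohol into bromide 5, which quaternises PPh3; the para aryloxy group assists ionisation, and the ester and benzyl ether tolerate the weak acid.

Step 4
Reactants: 7 4-(benzyloxy)-3-hydroxybenzaldehyde; 8 [4-(trimethylsilyl)phenyl]boronic acid
Product: 9 4-(benzyloxy)-3-[4-(trimethylsilyl)phenoxy]benzaldehyde
Conditions: Cu(OAc)2 (1 equiv), pyridine, 4 Å molecular sieves, CH2Cl2, open to air, rt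
Reagents that add atoms: none
Why: Chan–Lam O-arylation: transmetalation of 8 to divalent copper, oxidation to a trivalent copper aryl phenoxide and reductive elimination form the diaryl ether, with air returning copper to the divalent state; the room-temperature, fluoride-free and acid-free conditions leave the aryl–silicon bond intact.

Step 5
Reactants: 6 {3-(benzyloxy)-4-[3-(2-methoxy-2-oxoethyl)phenoxy]benzyl}triphenylphosphonium bromide; 9 4-(benzyloxy)-3-[4-(trimethylsilyl)phenoxy]benzaldehyde
Product: 11 methyl 2-{3-[2-(benzyloxy)-4-(2-{4-(benzyloxy)-3-[4-(trimethylsilyl)phenoxy]phenyl}ethenyl)phenoxy]phenyl}acetate (E/Z mixture), via phosphonium ylide 10 (not isolated)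
Conditions: K2CO3, 18-crown-6 (cat.), CH2Cl2, reflux
Reagents that add atoms: none
Why: Wittig reaction of a semi-stabilised benzylic ylide with an aryl aldehyde under solid–liquid phase transfer; the benzylic phosphonium C–H is far more acidic than the arylacetate C–H, so only ylide 10 forms, and the alkene geometry is irrelevant.

Step 6
Reactants: 11 methyl 2-{3-[2-(benzyloxy)-4-(2-{4-(benzyloxy)-3-[4-(trimethylsilyl)phenoxy]phenyl}ethenyl)phenoxy]phenyl}acetate (E/Z mixture)
Product: 12 methyl 2-{3-[2-hydroxy-4-(2-{4-hydroxy-3-[4-(trimethylsilyl)phenoxy]phenyl}ethyl)phenoxy]phenyl}acetate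
Conditions: H2 (1 atm), Pd/C, EtOAc/MeOH, rt
Reagents that add atoms: none
Why: Catalytic hydrogenation saturates the stilbene and hydrogenolyses both benzyl ethers in one operation; diaryl ethers, the methyl ester and the aryltrimethylsilane are inert to Pd/C under neutral conditions.

Step 7
Reactants: 12 methyl 2-{3-[2-hydroxy-4-(2-{4-hydroxy-3-[4-(trimethylsilyl)phenoxy]phenyl}ethyl)phenoxy]phenyl}acetate
Product: 13 methyl 2-{3-[2-(methanesulfonyloxy)-4-(2-{4-(methanesulfonyloxy)-3-[4-(trimethylsilyl)phenoxy]phenyl}ethyl)phenoxy]phenyl}acetate
Conditions: MsCl, Et3N, CH2Cl2, 0 °C
Reagents that add atoms: methanesulfonyl chloride, CS(=O)(=O)Cl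
Why: Standard O-sulfonylation of phenols; both hydroxyls are converted into electron-withdrawing mesylates that later deactivate rings A and D.

Step 8
Reactants: 13 methyl 2-{3-[2-(methanesulfonyloxy)-4-(2-{4-(methanesulfonyloxy)-3-[4-(trimethylsilyl)phenoxy]phenyl}ethyl)phenoxy]phenyl}acetate
Product: 14 2-{3-[2-(methanesulfonyloxy)-4-(2-{4-(methanesulfonyloxy)-3-[4-(trimethylsilyl)phenoxy]phenyl}ethyl)phenoxy]phenyl}acetic acid
Conditions: LiOH·H2O (1.5 equiv), THF/H2O, 0 °C; then cold dilute HCl
Reagents that add atoms: lithium hydroxide, [Li+].[OH-]
Why: Saponification of an unhindered arylacetic methyl ester, which is fast at 0 °C, whereas aryl mesylates need hot hydroxide for cleavage; the brief cold acidification is too mild to protodesilylate ring C.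

Step 9
Reactants: 14 2-{3-[2-(methanesulfonyloxy)-4-(2-{4-(methanesulfonyloxy)-3-[4-(trimethylsilyl)phenoxy]phenyl}ethyl)phenoxy]phenyl}acetic acid
Product: 15 2-{3-[2-(methanesulfonyloxy)-4-(2-{4-(methanesulfonyloxy)-3-[4-(trimethylsilyl)phenoxy]phenyl}ethyl)phenoxy]phenyl}acetyl chloride (used crude after evaporation)
Conditions: (COCl)2, DMF (cat.), CH2Cl2, 0 °C to rt; evaporate with toluene
Reagents that add atoms: oxalyl chloride, O=C(Cl)C(=O)Cl
Why: Acid chloride formation through the catalytic Vilsmeier-type chloroiminium species; the by-products are gases, and dry HCl in CH2Cl2 without a Lewis acid is too weakly acidic to cleave the aryl–silicon bond in the time needed.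

Step 10
Reactants: 15 2-{3-[2-(methanesulfonyloxy)-4-(2-{4-(methanesulfonyloxy)-3-[4-(trimethylsilyl)phenoxy]phenyl}ethyl)phenoxy]phenyl}acetyl chloride
Product: 17 macrocyclic aryl benzyl ketone bis(mesylate) (20-membered ring; carbonyl on ring C para to the ether oxygen; CH2 on ring B; mesyloxy groups on rings A and D), via acylium tetrachloroaluminate 16 (not isolated)
Conditions: AlCl3 (4 equiv), CH2Cl2, 0 °C to rt; 15 added by syringe pump over 12 h to a final concentration near 1 mM
Reagents that add atoms: none
Why: AlCl3 ionises 15 to the arylacetyl cation of 16, which attacks ring C at the silicon-bearing carbon; the σ-complex is stabilised by the para ether oxygen and by hyperconjugation with the C–Si bond, and chloride removes silicon as Me3SiCl to restore the arene (Friedel–Crafts ipso-acyldesilylation). The closest known reaction types are the high-dilution intramolecular Friedel–Crafts acylation that gives cyclophane ketones and the ipso-acylation of aryltrimethylsilanes by acid chlorides with AlCl3. The 20-membered ring closes by electrophilic aromatic substitution, the arene carbon attacking the acylium carbon whose carbon–oxygen multiple bond stays outside the new ring (formally an exo closure at a digonal carbon). No stereocentre is formed. The step needs site selectivity among four arenes and ring closure ahead of chain growth: ring C is the only ring with a donor oxygen and no deactivating group, and its reacting carbon is para to that oxygen and bears silicon, whereas rings A and D each carry a mesyloxy group, and ring B holds the electrophile and can react only between molecules, which slow addition into dilute AlCl3 suppresses. If silicon is lost to adventitious acid before acylation, the same carbon remains the preferred C–H site, so the regiochemical outcome is unchanged. Ketone 17 is complexed by AlCl3 and deactivated, so it is not acylated again.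

Step 11
Reactants: 17 macrocyclic aryl benzyl ketone bis(mesylate)
Product: 19 macrocyclic bis(mesylate) (the target with both phenols as methanesulfonates), via benzylic alcohol 18 (not isolated)
Conditions: Et3SiH (4 equiv), CF3CO2H/CH2Cl2, 0 °C to rt
Reagents that add atoms: none
Why: Ionic hydrogenation: hydride transfer to the protonated ketone gives alcohol 18, which ionises to a benzylic cation stabilised by the para aryloxy group and takes a second hydride; any stilbene formed by proton loss is reprotonated to the same cation, and aryl mesylates are stable to the acid.

Step 12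
Reactants: 19 macrocyclic bis(mesylate)
Product: 20 the target diphenol CNP0329842.0
Conditions: KOH, MeOH/H2O, reflux, under argon; then dilute HCl
Reagents that add atoms: none
Why: Basic cleavage of aryl methanesulfonates at sulfur releases both phenoxides with the aryl–oxygen bonds intact; diaryl ethers and the saturated bridges are inert, and exclusion of air protects the electron-rich phenoxides.

## Compound list

1 | 3-(benzyloxy)-4-fluorobenzaldehyde | O=Cc1ccc(F)c(OCc2ccccc2)c1 | starting material
2 | methyl 2-(3-hydroxyphenyl)acetate | COC(=O)Cc1cccc(O)c1 | starting material
3 | methyl 2-{3-[2-(benzyloxy)-4-formylphenoxy]phenyl}acetate | COC(=O)Cc1cccc(Oc2ccc(C=O)cc2OCc2ccccc2)c1 | intermediate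
4 | methyl 2-{3-[2-(benzyloxy)-4-(hydroxymethyl)phenoxy]phenyl}acetate | COC(=O)Cc1cccc(Oc2ccc(CO)cc2OCc2ccccc2)c1 | intermediate
5 | methyl 2-{3-[2-(benzyloxy)-4-(bromomethyl)phenoxy]phenyl}acetate (not isolated) | COC(=O)Cc1cccc(Oc2ccc(CBr)cc2OCc2ccccc2)c1 | intermediate
6 | {3-(benzyloxy)-4-[3-(2-methoxy-2-oxoethyl)phenoxy]benzyl}triphenylphosphonium bromide | COC(=O)Cc1cccc(Oc2ccc(C[P+](c3ccccc3)(c3ccccc3)c3ccccc3)cc2OCc2ccccc2)c1.[Br-] | intermediate
7 | 4-(benzyloxy)-3-hydroxybenzaldehyde | O=Cc1ccc(OCc2ccccc2)c(O)c1 | starting material
8 | [4-(trimethylsilyl)phenyl]boronic acid | C[Si](C)(C)c1ccc(B(O)O)cc1 | starting material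
9 | 4-(benzyloxy)-3-[4-(trimethylsilyl)phenoxy]benzaldehyde | O=Cc1ccc(OCc2ccccc2)c(Oc2ccc([Si](C)(C)C)cc2)c1 | intermediate
10 | phosphonium ylide of 6, methyl 2-{3-[2-(benzyloxy)-4-[(triphenylphosphoranylidene)methyl]phenoxy]phenyl}acetate (not isolated) | COC(=O)Cc1cccc(Oc2ccc(C=P(c3ccccc3)(c3ccccc3)c3ccccc3)cc2OCc2ccccc2)c1 | intermediate
11 | methyl 2-{3-[2-(benzyloxy)-4-(2-{4-(benzyloxy)-3-[4-(trimethylsilyl)phenoxy]phenyl}ethenyl)phenoxy]phenyl}acetate, E/Z mixture | COC(=O)Cc1cccc(Oc2ccc(C=Cc3ccc(OCc4ccccc4)c(Oc4ccc([Si](C)(C)C)cc4)c3)cc2OCc2ccccc2)c1 | intermediate
12 | methyl 2-{3-[2-hydroxy-4-(2-{4-hydroxy-3-[4-(trimethylsilyl)phenoxy]phenyl}ethyl)phenoxy]phenyl}acetate | COC(=O)Cc1cccc(Oc2ccc(CCc3ccc(O)c(Oc4ccc([Si](C)(C)C)cc4)c3)cc2O)c1 | intermediate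
13 | methyl 2-{3-[2-(methanesulfonyloxy)-4-(2-{4-(methanesulfonyloxy)-3-[4-(trimethylsilyl)phenoxy]phenyl}ethyl)phenoxy]phenyl}acetate | COC(=O)Cc1cccc(Oc2ccc(CCc3ccc(OS(C)(=O)=O)c(Oc4ccc([Si](C)(C)C)cc4)c3)cc2OS(C)(=O)=O)c1 | intermediate
14 | 2-{3-[2-(methanesulfonyloxy)-4-(2-{4-(methanesulfonyloxy)-3-[4-(trimethylsilyl)phenoxy]phenyl}ethyl)phenoxy]phenyl}acetic acid | OC(=O)Cc1cccc(Oc2ccc(CCc3ccc(OS(C)(=O)=O)c(Oc4ccc([Si](C)(C)C)cc4)c3)cc2OS(C)(=O)=O)c1 | intermediate
15 | 2-{3-[2-(methanesulfonyloxy)-4-(2-{4-(methanesulfonyloxy)-3-[4-(trimethylsilyl)phenoxy]phenyl}ethyl)phenoxy]phenyl}acetyl chloride | CS(=O)(=O)Oc1cc(CCc2ccc(OS(C)(=O)=O)c(Oc3ccc([Si](C)(C)C)cc3)c2)ccc1Oc1cccc(CC(=O)Cl)c1 | intermediate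
16 | arylacetylium tetrachloroaluminate derived from 15 (not isolated) | CS(=O)(=O)Oc1cc(CCc2ccc(OS(C)(=O)=O)c(Oc3ccc([Si](C)(C)C)cc3)c2)ccc1Oc1cccc(CC#[O+])c1.Cl[Al-](Cl)(Cl)Cl | intermediate
17 | macrocyclic aryl benzyl ketone bis(mesylate) (20-membered; C=O on ring C, CH2 on ring B) | CS(=O)(=O)Oc1cc2ccc1Oc1cccc(c1)CC(=O)c1ccc(cc1)Oc1cc(ccc1OS(C)(=O)=O)CC2 | intermediate
18 | macrocyclic benzylic alcohol bis(mesylate), racemic (not isolated) | CS(=O)(=O)Oc1cc2ccc1Oc1cccc(c1)CC(O)c1ccc(cc1)Oc1cc(ccc1OS(C)(=O)=O)CC2 | intermediate
19 | macrocyclic bis(mesylate) of the target | CS(=O)(=O)Oc1cc2ccc1Oc1cccc(c1)CCc1ccc(cc1)Oc1cc(ccc1OS(C)(=O)=O)CC2 | intermediate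
20 | CNP0329842.0, the macrocyclic bis(bibenzyl) diphenol | Oc1cc2ccc1Oc1cccc(c1)CCc1ccc(cc1)Oc1cc(ccc1O)CC2 | target

## Step count and risk assessment

Total: 12 steps. Longest linear sequence: 11 steps (steps 1, 2, 3, 5, 6, 7, 8, 9, 10, 11, 12). The other branch joins after the single step 4.

**Step 10 (key step).** The most likely failure is chain growth between molecules outrunning ring closure. The second is attack of the acylium ion at a C–H site, above all C4 of ring D (para to its ether oxygen), which would give a 14-membered ring. Cleavage of the aryl–silicon bond by traces of acid before acylation is a lesser concern because it leaves the same carbon as the preferred site.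

Fallback: the bond is made by a metal-mediated carbonyl addition whose site is fixed by a carbon–iodine bond. The fallback sets out from ester 13. ICl in CH2Cl2 at −78 °C replaces silicon by iodine (ipso-iododesilylation) to give the aryl iodide ester F1. DIBAL-H at −78 °C reduces the ester to the arylacetaldehyde F2. An intramolecular Nozaki–Hiyama–Kishi reaction (CrCl2, catalytic NiCl2, DMF, high dilution) adds the aryl–metal species to the aldehyde and closes the ring to alcohol 18, which is then isolated. The fallback rejoins the route at 18, which the conditions of step 11 reduce to 19.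

**Step 8.** Hydroxide may remove a mesyl group (attack at sulfur or elimination to sulfene) in competition with ester hydrolysis, giving mixtures of partly unmasked phenols.

Fallback: the order of events is changed so that no mesylate is exposed to prolonged hydroxide. From diphenol ester 12, LiOH in THF/H2O gives the diphenol acid F3. Schotten–Baumann mesylation (MsCl, aqueous NaOH/THF, 0 °C, short contact) then sulfonylates both phenoxides. Any mixed carboxylic–sulfonic anhydride is hydrolysed in the aqueous phase, and acidification returns acid 14.

**Step 11.** The second hydride transfer may be slow in the macrocycle, so the reaction may stall at alcohol 18 or its trifluoroacetate. The benzylic cation may also be trapped across the ring by another arene.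

Fallback: the cationic reduction is replaced by a hydrazone reduction that also removes the mesylates. From ketone 17, hydrazine hydrate and KOH in diethylene glycol at 130 °C, then 200 °C (Wolff–Kishner reduction, Huang-Minlon procedure), give the diphenol hydrazone F4. This loses dinitrogen and, after acidification, gives target 20 directly, bypassing 19 and step 12.

**Step 4.** The phenol of 7 is flanked by a benzyloxy group, so the copper-mediated coupling may be slow. Oxidative homocoupling or protodeboronation of 8 may then consume the boronic acid.

Fallback: the oxidative coupling is replaced by an Ullmann-type coupling with an aryl halide. From phenol 7, (4-bromophenyl)trimethylsilane F5 with CuI, N,N-dimethylglycine and Cs2CO3 in dioxane at 90 °C gives aldehyde 9. The aryl–silicon bond is stable to carbonate in the absence of fluoride.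

## Further compounds

F1 | step 10 | methyl 2-{3-[4-(2-{3-(4-iodophenoxy)-4-(methanesulfonyloxy)phenyl}ethyl)-2-(methanesulfonyloxy)phenoxy]phenyl}acetate | COC(=O)Cc1cccc(Oc2ccc(CCc3ccc(OS(C)(=O)=O)c(Oc4ccc(I)cc4)c3)cc2OS(C)(=O)=O)c1
F2 | step 10 | 2-{3-[4-(2-{3-(4-iodophenoxy)-4-(methanesulfonyloxy)phenyl}ethyl)-2-(methanesulfonyloxy)phenoxy]phenyl}acetaldehyde | O=CCc1cccc(Oc2ccc(CCc3ccc(OS(C)(=O)=O)c(Oc4ccc(I)cc4)c3)cc2OS(C)(=O)=O)c1
F3 | step 8 | 2-{3-[2-hydroxy-4-(2-{4-hydroxy-3-[4-(trimethylsilyl)phenoxy]phenyl}ethyl)phenoxy]phenyl}acetic acid | OC(=O)Cc1cccc(Oc2ccc(CCc3ccc(O)c(Oc4ccc([Si](C)(C)C)cc4)c3)cc2O)c1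
F4 | step 11 | hydrazone of the macrocyclic diphenol ketone (C=N–NH2 on the carbon attached to ring C) | Oc1cc2ccc1Oc1cccc(c1)CC(=NN)c1ccc(cc1)Oc1cc(ccc1O)CC2
F5 | step 4 | (4-bromophenyl)trimethylsilane | C[Si](C)(C)c1ccc(Br)cc1
A1 | alternative 1 | open bis(bibenzyl) with ring D as 2,6-dibromophenol, ring C as 2,6-dichlorophenol and ring A as methyl ether | COc1cc(CCc2cc(Br)c(O)c(Br)c2)ccc1Oc1cccc(CCc2cc(Cl)c(O)c(Cl)c2)c1
A2 | alternative 1 | trihalogenated macrocycle, ring A methyl ether | COc1cc2ccc1Oc1cccc(c1)CCc1cc(Cl)c(c(Cl)c1)Oc1cc(cc(Br)c1O)CC2
A3 | alternative 2 | 22-membered dithia macrocycle, dimethyl ether | COc1cc2ccc1Oc1cccc(c1)CSCc1ccc(cc1)Oc1cc(ccc1OC)CSC2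
A4 | alternative 2 | 22-membered bis(dibenzyl sulfone), dimethyl ether | COc1cc2ccc1Oc1cccc(c1)CS(=O)(=O)Cc1ccc(cc1)Oc1cc(ccc1OC)CS(=O)(=O)C2
A5 | alternative 2 | dimethyl ether of the target | COc1cc2ccc1Oc1cccc(c1)CCc1ccc(cc1)Oc1cc(ccc1OC)CC2
A6 | alternative 3 | open precursor with ring A phenol and ring B as 2-(trimethylsilyl)-1,3-bis(triflate) | COc1cc(CCc2ccc(OC)c(Oc3ccc(CCc4cc(OS(=O)(=O)C(F)(F)F)c([Si](C)(C)C)c(OS(=O)(=O)C(F)(F)F)c4)cc3)c2)ccc1O
A7 | alternative 3 | 3-(triflyloxy)aryne generated from A6 | COc1cc(CCc2ccc(OC)c(Oc3ccc(CCC4=CC#CC(OS(=O)(=O)C(F)(F)F)=C4)cc3)c2)ccc1O
A8 | alternative 3 | macrocyclic aryl triflate, dimethyl ether | COc1cc2ccc1Oc1cc(OS(=O)(=O)C(F)(F)F)cc(c1)CCc1ccc(cc1)Oc1cc(ccc1OC)CC2
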